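## Retrosynthetic overview

1. The interflavanyl C4–C6' bond is cut last. The upper unit is a flavan-3,4-diol (donor of the C4 cation); the lower unit is a C6'-boronic acid kept at the 4'-ketone level, which is reduced only after union and deprotection.
2. Both halves come from one 6-bromo-dihydroflavonol. Its ring C is made in one flask from a 2-fluoroaryl alkoxymethyl ketone and 3,4-bis(benzyloxy)benzaldehyde: an asymmetric boron aldol forms C2–C3, then the aldolate oxygen displaces fluoride on ring A to form O1–C8a.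
3. Enabling feature: the C4 oxygen of ring C. As a ketone it makes C3–H enolisable and, sitting ortho to C8a on ring A, turns C8a–F into an SNAr site; O1 and C2 are the C=O of the ring B aldehyde.
4. The 3,4-cis (4β) interflavanyl bond is set by aryl transfer from boron tethered to the upper 3-OH.
5. Ring order: rings A and B are bought; ring C of the monomer (used twice); interflavanyl bond; global hydrogenolysis; reduction of the lower C4 ketone to the 3,4-trans diol.

Key step: step 5

Assumption: (−)-Ipc2BOTf (from (+)-α-pinene) is taken to deliver the Z enol borinate to the Si face of the aldehyde; if the sense is the opposite, the antipodal reagent is used and nothing else changes.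

## Route

Step 1
Reactants: 1 2-bromo-5-fluorophenol
Product: 2 2-bromo-5-fluoro-4-iodophenol
Conditions: NIS (1.05 equiv), TsOH·H2O (10 mol %), MeCN, 0 to 20 °C
Reagents that add atoms: N-iodosuccinimide, O=C1CCC(=O)N1I
Why: Electrophilic aromatic iodination, in which the hydroxyl group directs to its free para position (also ortho to fluorine) in preference to the ortho position flanked by OH and F.

Step 2
Reactants: 2 2-bromo-5-fluoro-4-iodophenol
Product: 3 1-(benzyloxy)-2-bromo-5-fluoro-4-iodobenzene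
Conditions: BnBr (1.1 equiv), K2CO3, DMF, 20 °C
Reagents that add atoms: benzyl bromide, BrCc1ccccc1
Why: Williamson ether synthesis on an acidic halophenol should be clean and protects the future 7-OH as a hydrogenolysable ether.

Step 3
Reactants: 4 naphthalen-2-ylmethanol, 5 2-chloro-N-methoxy-N-methylacetamide
Product: 6 N-methoxy-N-methyl-2-(naphthalen-2-ylmethoxy)acetamide
Conditions: NaH (1.1 equiv), THF, 0 °C; then 5, Bu4NI (5 mol %), 0 to 20 °C
Reagents that add atoms: none
Why: Williamson ether synthesis by SN2 displacement at the α-chloro amide, whose Weinreb carbonyl resists alkoxide attack.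

Step 4
Reactants: 3 1-(benzyloxy)-2-bromo-5-fluoro-4-iodobenzene, 6 N-methoxy-N-methyl-2-(naphthalen-2-ylmethoxy)acetamide
Product: 8 1-[4-(benzyloxy)-5-bromo-2-fluorophenyl]-2-(naphthalen-2-ylmethoxy)ethan-1-one, via aryl Grignard reagent 7 (not isolated)
Conditions: i-PrMgCl·LiCl (1.05 equiv), THF, −40 °C; then 6, −40 to 0 °C; aq. NH4Cl
Reagents that add atoms: none
Why: Iodine–magnesium exchange is much faster at C–I than at C–Br and the ortho-fluoro Grignard reagent should not eliminate to an aryne at −40 °C, and the Weinreb ketone synthesis stops at the ketone through the chelated tetrahedral adduct.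

Step 5
Reactants: 8 1-[4-(benzyloxy)-5-bromo-2-fluorophenyl]-2-(naphthalen-2-ylmethoxy)ethan-1-one, 9 3,4-bis(benzyloxy)benzaldehyde
Product: 13 (2R,3R)-7-(benzyloxy)-2-[3,4-bis(benzyloxy)phenyl]-6-bromo-3-(naphthalen-2-ylmethoxy)chroman-4-one, via Z enol borinate 10 (not isolated), via syn boron aldolate 11 (not isolated), via cis flavanone 12 (not isolated)
Conditions: (−)-Ipc2BOTf (1.3 equiv), i-Pr2NEt (1.5 equiv), CH2Cl2, −78 °C; 9, −78 to −20 °C; then CsF (1.5 equiv), 18-crown-6 (0.2 equiv), THF, −20 to 20 °C; H2O2, pH 7 sodium phosphate buffer, MeOH work-up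
Reagents that add atoms: none
Why: Proposed new method: i-Pr2NEt and (−)-Ipc2BOTf enolise 8 to the Z enol borinate 10, which adds to the Si face of 9 through a closed chair transition state to give the syn (2R) boron aldolate 11; fluoride then takes up boron (strong B–F bond) and the freed C2 alkoxide attacks C8a, whose fluoride sits ortho to the C4 ketone, in an addition–elimination (SNAr). The closest known reaction types are the diisopinocampheylboron aldol reaction of ketones, the base-induced SNAr closure of 3-hydroxy-1-(2-fluoroaryl)propan-1-ones to chroman-4-ones and the fluoride-triggered O-arylation of silyl ethers by fluoroarenes; new is their union in one flask, with boron as the group exchanged for aryl. Ring C closes by formal 6-endo-trig addition of oxygen to the C8a=C4a–C4=O unit of ring A through a Meisenheimer anion that expels fluoride. C2 is set by the isopinocampheyl ligands (reagent control), and C3 ends trans to the C2 aryl group by base-mediated equilibration of cis flavanone 12 to the diequatorial isomer (thermodynamic control), so the syn or anti outcome of the aldol does not matter. The step needs O-arylation by the C2 oxygen only and substitution of fluoride only: the C3 oxygen is blocked as the naphthylmethyl ether, which excludes five-membered ring closure, and the bromide is meta to the ketone and unactivated. Ring closure must outrun retro-aldol cleavage of the free alkoxide, which is why boron is removed only at −20 °C next to the activated C–F carbon.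

Step 6
Reactants: 13 (2R,3R)-7-(benzyloxy)-2-[3,4-bis(benzyloxy)phenyl]-6-bromo-3-(naphthalen-2-ylmethoxy)chroman-4-one
Product: 14 (2R,3R)-7-(benzyloxy)-2-[3,4-bis(benzyloxy)phenyl]-6-bromo-3-hydroxychroman-4-one
Conditions: DDQ (1.5 equiv), CH2Cl2/pH 7 buffer (10:1), 0 to 20 °C
Reagents that add atoms: none
Why: Oxidative cleavage of the 2-naphthylmethyl ether by DDQ is much faster than attack on benzyl ethers, and at the ketone level C4 cannot be oxidised.

Step 7
Reactants: 14 (2R,3R)-7-(benzyloxy)-2-[3,4-bis(benzyloxy)phenyl]-6-bromo-3-hydroxychroman-4-one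
Product: 15 (2R,3S,4R)-7-(benzyloxy)-2-[3,4-bis(benzyloxy)phenyl]-6-bromochromane-3,4-diol
Conditions: NaBH4 (2 equiv), THF/MeOH, 0 °C
Reagents that add atoms: none
Why: Hydride reduction of a dihydroflavonol should proceed by axial attack to the 2,3-trans-3,4-trans diol (substrate control); the C4 configuration is in any case erased in step 9.

Step 8
Reactants: 13 (2R,3R)-7-(benzyloxy)-2-[3,4-bis(benzyloxy)phenyl]-6-bromo-3-(naphthalen-2-ylmethoxy)chroman-4-one
Product: 16 [(2R,3R)-7-(benzyloxy)-2-[3,4-bis(benzyloxy)phenyl]-3-(naphthalen-2-ylmethoxy)-4-oxochroman-6-yl]boronic acid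
Conditions: B2(OH)4 (2 equiv), KOAc (3 equiv), Pd(OAc)2 (2 mol %), XPhos (4 mol %), EtOH, 80 °C
Reagents that add atoms: tetrahydroxydiboron, OB(O)B(O)O
Why: Miyaura-type palladium-catalysed borylation of an aryl bromide with tetrahydroxydiboron under acetate base tolerates the ketone and ethers and should give the boronic acid directly.

Step 9
Reactants: 15 (2R,3S,4R)-7-(benzyloxy)-2-[3,4-bis(benzyloxy)phenyl]-6-bromochromane-3,4-diol, 16 [(2R,3R)-7-(benzyloxy)-2-[3,4-bis(benzyloxy)phenyl]-3-(naphthalen-2-ylmethoxy)-4-oxochroman-6-yl]boronic acid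
Product: 18 (2R,3R)-7-(benzyloxy)-6-[(2R,3S,4S)-7-(benzyloxy)-2-[3,4-bis(benzyloxy)phenyl]-6-bromo-3-hydroxychroman-4-yl]-2-[3,4-bis(benzyloxy)phenyl]-3-(naphthalen-2-ylmethoxy)chroman-4-one, via cyclic boronate 17 (not isolated)
Conditions: 4 Å MS, CH2Cl2, 20 °C; then Sc(OTf)3 (10 mol %), CH2Cl2/MeNO2, −20 to 20 °C; aq. pH 7 buffer
Reagents that add atoms: none
Why: Proposed new method: the diol and the boronic acid condense to dioxaborolane 17, Sc(OTf)3 ionises the benzylic C4–O bond (cation stabilised by the para 7-benzyloxy group) while boron stays on O3, and the electron-rich aryl group shifts from boron to C4 through a five-membered transition state on the face of O3, which should fix both the 3,4-cis (4β) configuration and the ipso (C6') site; the closest known reaction types are the Petasis borono-Mannich reaction of α-hydroxy aldehydes, hydroxyl-directed additions of boronates to cyclic N-acyliminium and oxocarbenium ions, and acid-promoted substitution of π-activated benzylic alcohols by aryl boron reagents.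

Step 10
Reactants: 18 (2R,3R)-7-(benzyloxy)-6-[(2R,3S,4S)-7-(benzyloxy)-2-[3,4-bis(benzyloxy)phenyl]-6-bromo-3-hydroxychroman-4-yl]-2-[3,4-bis(benzyloxy)phenyl]-3-(naphthalen-2-ylmethoxy)chroman-4-one
Product: 19 (2R,3R)-2-(3,4-dihydroxyphenyl)-6-[(2R,3S,4S)-2-(3,4-dihydroxyphenyl)-3,7-dihydroxychroman-4-yl]-3,7-dihydroxychroman-4-one
Conditions: H2 (1 atm), Pd(OH)2/C, Et3N (1.2 equiv), THF/MeOH, 20 °C
Reagents that add atoms: none
Why: Hydrogenolysis should remove the six benzyl ethers, the naphthylmethyl ether and the aryl bromide in one operation, while the aryl ketone (a vinylogous ester through the para oxygen) and the interflavanyl bond are expected to survive the buffered conditions.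

Step 11
Reactants: 19 (2R,3R)-2-(3,4-dihydroxyphenyl)-6-[(2R,3S,4S)-2-(3,4-dihydroxyphenyl)-3,7-dihydroxychroman-4-yl]-3,7-dihydroxychroman-4-one
Product: 20 (2R,3S,4S)-2-(3,4-dihydroxyphenyl)-4-[(2R,3S,4R)-2-(3,4-dihydroxyphenyl)-3,4,7-trihydroxychroman-6-yl]chromane-3,7-diol
Conditions: NaBH4 (excess), EtOH, 0 °C; AcOH to pH 6
Reagents that add atoms: none
Why: Hydride reduction of a free-phenolic dihydroflavonol should occur by axial attack to place the new 4-OH equatorial and trans to the 3-OH (substrate control), giving the 2,3-trans-3,4-trans diol of the lower unit.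

## Compound list

1 | 2-bromo-5-fluorophenol | Oc1cc(F)ccc1Br | starting material
2 | 2-bromo-5-fluoro-4-iodophenol | Oc1cc(F)c(I)cc1Br | intermediate
3 | 1-(benzyloxy)-2-bromo-5-fluoro-4-iodobenzene | Fc1cc(OCc2ccccc2)c(Br)cc1I | intermediate
4 | naphthalen-2-ylmethanol | OCc1ccc2ccccc2c1 | starting material
5 | 2-chloro-N-methoxy-N-methylacetamide | CON(C)C(=O)CCl | starting material
6 | N-methoxy-N-methyl-2-(naphthalen-2-ylmethoxy)acetamide | CON(C)C(=O)COCc1ccc2ccccc2c1 | intermediate
7 | [4-(benzyloxy)-5-bromo-2-fluorophenyl]magnesium chloride (not isolated) | Cl[Mg]c1cc(Br)c(OCc2ccccc2)cc1F | intermediate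
8 | 1-[4-(benzyloxy)-5-bromo-2-fluorophenyl]-2-(naphthalen-2-ylmethoxy)ethan-1-one | O=C(COCc1ccc2ccccc2c1)c1cc(Br)c(OCc2ccccc2)cc1F | intermediate
9 | 3,4-bis(benzyloxy)benzaldehyde | O=Cc1ccc(OCc2ccccc2)c(OCc2ccccc2)c1 | starting material
10 | (Z)-enol diisopinocampheylborinate of 8 (not isolated) | Fc1cc(OCc2ccccc2)c(Br)cc1/C(OB([C@@H]1C[C@@H]2C[C@H]([C@H]1C)C2(C)C)[C@@H]1C[C@@H]2C[C@H]([C@H]1C)C2(C)C)=C/OCc1ccc2ccccc2c1 | intermediate
11 | (2S,3R)-1-[4-(benzyloxy)-5-bromo-2-fluorophenyl]-3-[3,4-bis(benzyloxy)phenyl]-3-[(diisopinocampheylboryl)oxy]-2-(naphthalen-2-ylmethoxy)propan-1-one (syn, not isolated) | O=C(c1cc(Br)c(OCc2ccccc2)cc1F)[C@@H](OCc1ccc2ccccc2c1)[C@H](OB([C@@H]1C[C@@H]2C[C@H]([C@H]1C)C2(C)C)[C@@H]1C[C@@H]2C[C@H]([C@H]1C)C2(C)C)c1ccc(OCc2ccccc2)c(OCc2ccccc2)c1 | intermediate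
12 | (2R,3S)-7-(benzyloxy)-2-[3,4-bis(benzyloxy)phenyl]-6-bromo-3-(naphthalen-2-ylmethoxy)chroman-4-one (2,3-cis, not isolated) | Brc1cc2c(cc1OCc1ccccc1)O[C@H](c1ccc(OCc3ccccc3)c(OCc3ccccc3)c1)[C@H](OCc1ccc3ccccc3c1)C2=O | intermediate
13 | (2R,3R)-7-(benzyloxy)-2-[3,4-bis(benzyloxy)phenyl]-6-bromo-3-(naphthalen-2-ylmethoxy)chroman-4-one (2,3-trans) | Brc1cc2c(cc1OCc1ccccc1)O[C@H](c1ccc(OCc3ccccc3)c(OCc3ccccc3)c1)[C@@H](OCc1ccc3ccccc3c1)C2=O | intermediate
14 | (2R,3R)-7-(benzyloxy)-2-[3,4-bis(benzyloxy)phenyl]-6-bromo-3-hydroxychroman-4-one | Brc1cc2c(cc1OCc1ccccc1)O[C@H](c1ccc(OCc3ccccc3)c(OCc3ccccc3)c1)[C@@H](O)C2=O | intermediate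
15 | (2R,3S,4R)-7-(benzyloxy)-2-[3,4-bis(benzyloxy)phenyl]-6-bromochromane-3,4-diol | Brc1cc2c(cc1OCc1ccccc1)O[C@H](c1ccc(OCc3ccccc3)c(OCc3ccccc3)c1)[C@@H](O)[C@@H]2O | intermediate
16 | [(2R,3R)-7-(benzyloxy)-2-[3,4-bis(benzyloxy)phenyl]-3-(naphthalen-2-ylmethoxy)-4-oxochroman-6-yl]boronic acid | OB(O)c1cc2c(cc1OCc1ccccc1)O[C@H](c1ccc(OCc3ccccc3)c(OCc3ccccc3)c1)[C@@H](OCc1ccc3ccccc3c1)C2=O | intermediate
17 | cyclic 3,4-O-boronate (1,3,2-dioxaborolane) of diol 15 with boronic acid 16 (not isolated) | Brc1cc2c(cc1OCc1ccccc1)O[C@H](c1ccc(OCc3ccccc3)c(OCc3ccccc3)c1)[C@H]1OB(c3cc4c(cc3OCc3ccccc3)O[C@H](c3ccc(OCc5ccccc5)c(OCc5ccccc5)c3)[C@@H](OCc3ccc5ccccc5c3)C4=O)O[C@H]21 | intermediate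
18 | (2R,3R)-7-(benzyloxy)-6-[(2R,3S,4S)-7-(benzyloxy)-2-[3,4-bis(benzyloxy)phenyl]-6-bromo-3-hydroxychroman-4-yl]-2-[3,4-bis(benzyloxy)phenyl]-3-(naphthalen-2-ylmethoxy)chroman-4-one | Brc1cc2c(cc1OCc1ccccc1)O[C@H](c1ccc(OCc3ccccc3)c(OCc3ccccc3)c1)[C@@H](O)[C@H]2c1cc2c(cc1OCc1ccccc1)O[C@H](c1ccc(OCc3ccccc3)c(OCc3ccccc3)c1)[C@@H](OCc1ccc3ccccc3c1)C2=O | intermediate
19 | (2R,3R)-2-(3,4-dihydroxyphenyl)-6-[(2R,3S,4S)-2-(3,4-dihydroxyphenyl)-3,7-dihydroxychroman-4-yl]-3,7-dihydroxychroman-4-one (fisetinidol-(4β→6)-fustin) | Oc1ccc2c(c1)O[C@H](c1ccc(O)c(O)c1)[C@@H](O)[C@H]2c1cc2c(cc1O)O[C@H](c1ccc(O)c(O)c1)[C@@H](O)C2=O | intermediate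
20 | (2R,3S,4S)-2-(3,4-dihydroxyphenyl)-4-[(2R,3S,4R)-2-(3,4-dihydroxyphenyl)-3,4,7-trihydroxychroman-6-yl]chromane-3,7-diol | Oc1ccc2c(c1)O[C@H](c1ccc(O)c(O)c1)[C@@H](O)[C@H]2c1cc2c(cc1O)O[C@H](c1ccc(O)c(O)c1)[C@@H](O)[C@@H]2O | target

## Step count and risks

Total step count: 11. Longest linear sequence: 9 steps (1, 2, 4, 5, 6, 7, 9, 10, 11).

**Step 5 (key step).** The free alkoxide released from boron may undergo retro-aldol cleavage and unselective re-addition before ring closure, eroding the enantiomeric purity at C2. The facial selectivity of the boron aldol on an electron-rich aldehyde may also be insufficient, and base may open the ring between O1 and C2 during the C3 equilibration.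

Fallback: ring C is closed instead by phenol attack on a chalcone epoxide. It sets out from aldehyde 9 and commercial 1-(5-bromo-2,4-dihydroxyphenyl)ethanone. The non-chelated 4-OH is benzylated (BnBr, K2CO3, acetone) to 1-[4-(benzyloxy)-5-bromo-2-hydroxyphenyl]ethanone F1. The 2-OH is protected (MOMCl, i-Pr2NEt) to give 1-[4-(benzyloxy)-5-bromo-2-(methoxymethoxy)phenyl]ethanone F2. Claisen–Schmidt condensation with 9 (KOH, EtOH) should give (E)-1-[4-(benzyloxy)-5-bromo-2-(methoxymethoxy)phenyl]-3-[3,4-bis(benzyloxy)phenyl]prop-2-en-1-one F3. Juliá–Colonna epoxidation (poly-L-leucine, urea–H2O2, DBU, THF) should give the (αR,βS)-epoxy ketone F4. HCl in MeOH/THF removes the methoxymethyl group, and the freed phenol opens the oxirane at the benzylic carbon with inversion. The fallback comes back to the route at 14, and at 13 after O-alkylation of 14 with 2-(bromomethyl)naphthalene and Ag2O.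

**Step 9.** After ionisation of 17, undirected intermolecular arylation, protodeboronation of the electron-rich aryl boron unit, or a 1,2-hydride shift to the flavan-3-one may compete with the intramolecular aryl transfer. The result would be loss of the 3,4-cis selectivity or of the coupling itself.

Fallback: the classical acid-catalysed self-condensation. It sets out from 15. Hydrogenolysis (H2, Pd(OH)2/C, Et3N, THF/MeOH) should give (2R,3S,4R)-2-(3,4-dihydroxyphenyl)chromane-3,4,7-triol F5 ((+)-mollisacacidin). In 0.1 M aqueous HCl at 20 °C the C4 benzylic cation of one molecule is attacked by C6 of a second (Friedel–Crafts alkylation). This is expected to give 20 together with its 4α epimer, fisetinidol-(4α→6)-mollisacacidin F6, and higher oligomers. Chromatography on Sephadex LH-20 separates 20, so the fallback comes back to the route at 20.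

**Step 10.** The amine needed to take up HBr may slow O-debenzylation. It may also induce ring opening and epimerisation at C2/C3 of the free-phenolic dihydroflavonol unit, and prolonged exposure risks over-reduction of the ketone.

Fallback: debromination and debenzylation are separated. It sets out from 18. Homogeneous hydrodebromination (Pd(OAc)2, PPh3, HCO2H/Et3N, DMF, 60 °C) on the fully protected compound should give the bromine-free analogue of 18 with unchanged configuration, F7. Hydrogenolysis of F7 without base (H2, Pd(OH)2/C, THF/MeOH) then comes back to the route at 19.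

## Further compounds

F1 | step 5 | 1-[4-(benzyloxy)-5-bromo-2-hydroxyphenyl]ethanone | CC(=O)c1cc(Br)c(OCc2ccccc2)cc1O
F2 | step 5 | 1-[4-(benzyloxy)-5-bromo-2-(methoxymethoxy)phenyl]ethanone | CC(=O)c1cc(Br)c(OCc2ccccc2)cc1OCOC
F3 | step 5 | (E)-1-[4-(benzyloxy)-5-bromo-2-(methoxymethoxy)phenyl]-3-[3,4-bis(benzyloxy)phenyl]prop-2-en-1-one | O=C(/C=C/c1ccc(OCc2ccccc2)c(OCc2ccccc2)c1)c1cc(Br)c(OCc2ccccc2)cc1OCOC
F4 | step 5 | [4-(benzyloxy)-5-bromo-2-(methoxymethoxy)phenyl]{(2R,3S)-3-[3,4-bis(benzyloxy)phenyl]oxiran-2-yl}methanone | O=C(c1cc(Br)c(OCc2ccccc2)cc1OCOC)[C@@H]1O[C@H]1c1ccc(OCc2ccccc2)c(OCc2ccccc2)c1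
F5 | step 9 | (2R,3S,4R)-2-(3,4-dihydroxyphenyl)chromane-3,4,7-triol | Oc1ccc2c(c1)O[C@H](c1ccc(O)c(O)c1)[C@@H](O)[C@@H]2O
F6 | step 9 | (2R,3S,4R)-2-(3,4-dihydroxyphenyl)-4-[(2R,3S,4R)-2-(3,4-dihydroxyphenyl)-3,4,7-trihydroxychroman-6-yl]chromane-3,7-diol (4α epimer of 20) | Oc1ccc2c(c1)O[C@H](c1ccc(O)c(O)c1)[C@@H](O)[C@@H]2c1cc2c(cc1O)O[C@H](c1ccc(O)c(O)c1)[C@@H](O)[C@@H]2O
F7 | step 10 | 6-debromo analogue of 18 (upper unit 2,3-trans-3,4-cis, lower unit 2R,3R) | c1cc2c(cc1OCc1ccccc1)O[C@H](c1ccc(OCc3ccccc3)c(OCc3ccccc3)c1)[C@@H](O)[C@H]2c1cc2c(cc1OCc1ccccc1)O[C@H](c1ccc(OCc3ccccc3)c(OCc3ccccc3)c1)[C@@H](OCc1ccc3ccccc3c1)C2=O
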